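**Plan**

- Retrosynthesis (acid numbering: C1 = lactone carbonyl, C26 = OCH2): the C6–C7 ring bond is cut first, after retro-hydrogenation to the C6=C7 olefin; then the ester C1–O bond; then the C16–C17 bond of the long chain.
- Forward: C16–C17 is joined by a copper-catalysed Grignard coupling of two commercial C11 and C10 bromides, the chain is esterified with hept-6-enoic acid, the only ring (the 27-membered lactone) is closed by ring-closing metathesis at C6=C7, and the olefin is hydrogenated.
- Enabling feature: the ring is one unbranched, strain-free 27-membered polymethylene lactone whose only functional group is the O–C1(=O) ester. C6 and C7 lie five methylenes from C1 and twenty carbons from the ring oxygen, so both can be brought in as unhindered terminal vinyl carbons, and a carbene at C6 cannot form a small-ring chelate with the C1 carbonyl.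
- Stereochemistry: the target has no stereocentre. The only stereo-element that arises, the E/Z geometry of the C6=C7 olefin, is erased in the last step.

Key step: step 3

Remark: the metathesis product 9 is handled as its E/Z mixture and drawn as the E isomer, since both isomers converge on the target.

**Route**

Step 1
Reactants: 1 11-bromoundec-1-ene; 2 10-bromodecan-1-ol
Product: 6 henicos-20-en-1-ol, via undec-10-enylmagnesium bromide 3 (not isolated), via bromomagnesium 10-bromodecan-1-olate 4 (not isolated), via bromomagnesium henicos-20-en-1-olate 5 (not isolated)
Conditions: 1 (2.5 equiv), Mg turnings, THF, 40 °C; then added to 2 (1 equiv), THF, −20 °C; Li2CuCl4 (3 mol %), −20 °C → rt; 1 M HCl work-up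
Reagents that add atoms: none
Why: Copper-catalysed Grignard–alkyl bromide sp3–sp3 cross-coupling: the first equivalent of 3 turns the hydroxyl of 2 into its magnesium alkoxide 4, which masks it in situ, and the second equivalent displaces the primary bromide under Li2CuCl4 catalysis; the terminal olefin is inert and no stereocentre is formed.

Step 2
Reactants: 6 henicos-20-en-1-ol; 7 hept-6-enoic acid
Product: 8 henicos-20-en-1-yl hept-6-enoate
Conditions: DCC (1.1 equiv), DMAP (10 mol %), CH2Cl2, 0 °C → rt
Reagents that add atoms: none
Why: Steglich esterification: carbodiimide activation of the acid with DMAP as acyl-transfer catalyst should acylate the unhindered primary alcohol under neutral conditions that leave both terminal olefins in place; no stereocentre is formed.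

Step 3
Reactants: 8 henicos-20-en-1-yl hept-6-enoate
Product: 9 oxacycloheptacos-7-en-2-one (hexacos-6-en-26-olide; E/Z mixture, drawn as E)
Conditions: second-generation Grubbs catalyst RuCl2(=CHPh)(PCy3)(H2IMes) (5 mol %), 1,4-benzoquinone (10 mol %), CH2Cl2 (2 mM, slow addition of 8), 40 °C, argon sparge
Reagents that add atoms: none
Why: Ring-closing olefin metathesis: the ruthenium benzylidene initiates at either terminal vinyl group, and the resulting alkylidene at C6 (or C7) takes up the other vinyl group by [2+2] cycloaddition and cycloreversion through a ruthenacyclobutane, releasing ethylene and forming the C6=C7 bond. The closest known reaction type is the macrocyclic ring-closing metathesis of ω-alkenyl ω-alkenoates to large-ring musk lactones with ruthenium carbenes. The single ring, the 27-membered lactone, closes end to end by union of the two internal vinyl carbons; it is strain-free, so closure is driven by loss of ethylene and is reversible, which lets oligomers back-bite to the monomeric ring at high dilution. No stereocentre is formed, and the E/Z geometry of the new olefin is left uncontrolled because step 4 removes it. The selectivity needed is ring closure over acyclic diene metathesis oligomerisation and over double-bond migration; the first is secured by the 2 mM concentration, slow addition and removal of ethylene, the second by 1,4-benzoquinone as a scavenger of ruthenium hydride species. In the substrate, the five methylenes between the C1 carbonyl and C6 rule out a stable five- or six-membered carbonyl chelate of the propagating carbene, and both olefins are unhindered monosubstituted alkenes.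

Step 4
Reactants: 9 oxacycloheptacos-7-en-2-one
Product: 10 26-hexacosanolide (oxacycloheptacosan-2-one)
Conditions: H2 (1 atm), Pd/C (10 wt % Pd on carbon), EtOAc, rt
Reagents that add atoms: none
Why: Heterogeneous catalytic hydrogenation of an isolated disubstituted olefin: both geometric isomers of 9 should converge on the saturated lactone, and the ester is inert under these conditions; no stereocentre is formed.

**Compound list**

1 | 11-bromoundec-1-ene | C=CCCCCCCCCCBr | starting material
2 | 10-bromodecan-1-ol | OCCCCCCCCCCBr | starting material
3 | undec-10-enylmagnesium bromide | C=CCCCCCCCCC[Mg]Br | intermediate (not isolated)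
4 | bromomagnesium 10-bromodecan-1-olate | Br[Mg]OCCCCCCCCCCBr | intermediate (not isolated)
5 | bromomagnesium henicos-20-en-1-olate | C=CCCCCCCCCCCCCCCCCCCCO[Mg]Br | intermediate (not isolated)
6 | henicos-20-en-1-ol | C=CCCCCCCCCCCCCCCCCCCCO | intermediate
7 | hept-6-enoic acid | C=CCCCCC(=O)O | starting material
8 | henicos-20-en-1-yl hept-6-enoate | C=CCCCCC(=O)OCCCCCCCCCCCCCCCCCCCC=C | intermediate
9 | oxacycloheptacos-7-en-2-one (E/Z mixture, drawn as E) | O=C1CCCC/C=C/CCCCCCCCCCCCCCCCCCCO1 | intermediate
10 | 26-hexacosanolide (oxacycloheptacosan-2-one), no stereocentre | O=C1CCCCCCCCCCCCCCCCCCCCCCCCCO1 | target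

**Totals**

Total step count: 4
Longest linear sequence: 4 steps (1 or 2 → 6 → 8 → 9 → 10)

**Steps most likely to fail**

Step 3 (ring-closing metathesis). Acyclic diene metathesis oligomerisation may outrun closure of the 27-membered ring, and migration of a terminal double bond before closure would lead to ring-contracted homologues that are hard to separate. The fallback sets out from 6 and 7 and comes back to the route at 10; it forms the C6–C7 bond intermolecularly and closes the ring at the lactone C–O bond instead. Cross-metathesis of 6 with an excess of 7 (second-generation Grubbs catalyst RuCl2(=CHPh)(PCy3)(H2IMes), CH2Cl2, 40 °C) should give 26-hydroxyhexacos-6-enoic acid F1 as an E/Z mixture. Hydrogenation (H2, Pd/C, THF, rt) should give 26-hydroxyhexacosanoic acid F2. Yamaguchi macrolactonisation (2,4,6-trichlorobenzoyl chloride, Et3N, THF, then slow addition to DMAP in toluene at reflux under high dilution) should then give 10 directly.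

Step 1 (Grignard coupling on the unprotected bromo alcohol). The magnesium alkoxide may precipitate at low temperature and stall the substitution, and homocoupling may consume the Grignard reagent. The fallback sets out from 2 (with Grignard reagent 3 made from 1 as in the route) and comes back at 6; it replaces the magnesium alkoxide by a neutral acetal. Treatment of 2 with 3,4-dihydro-2H-pyran and PPTS in CH2Cl2 should give 2-[(10-bromodecyl)oxy]oxane F3 (racemic at the acetal carbon). Coupling with 3 (1.3 equiv; Li2CuCl4 3 mol %, THF, −20 °C → rt) should give 2-(henicos-20-en-1-yloxy)oxane F4. Acetal exchange (PPTS, MeOH, 50 °C) should release 6.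

Step 2 (carbodiimide esterification). The activated acid may rearrange to an unreactive N-acylurea if the waxy, sparingly soluble alcohol intercepts it slowly. The fallback sets out from 6 and 7 and comes back at 8; it activates the alcohol in place of the acid. A Mitsunobu esterification (PPh3, DIAD, THF, 0 °C → rt) should turn the primary hydroxyl of 6 into an alkoxyphosphonium leaving group, which the carboxylate of 7 displaces at the unhindered CH2. No new compound is made on the way.

**Further compounds**

F1 | step 3 | 26-hydroxyhexacos-6-enoic acid (E/Z mixture, drawn as E) | OC(=O)CCCC/C=C/CCCCCCCCCCCCCCCCCCCO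
F2 | step 3 | 26-hydroxyhexacosanoic acid | OC(=O)CCCCCCCCCCCCCCCCCCCCCCCCCO
F3 | step 1 | 2-[(10-bromodecyl)oxy]oxane (racemic) | BrCCCCCCCCCCOC1CCCCO1
F4 | step 1 | 2-(henicos-20-en-1-yloxy)oxane (racemic) | C=CCCCCCCCCCCCCCCCCCCCOC1CCCCO1
F0 | step 2 | none | none
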